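**Strategy.** The plan cuts the C2–C3 bond of both 6-bromoindole rings. It exploits the fact that each indole C3 is bonded to an imidazole carbon (C2 or C4) while C2 is a lone CH on N1. C3 can therefore begin as a diaryl ketone carbon and C2 as a formamide carbon. A single exposure to low-valent titanium unites these two like-polarised carbonyl carbons at both sites, closing both pyrrole rings and giving the aromatic bis-indole directly. The substrate is an N1-SEM imidazole carrying 4-bromo-2-formamidobenzoyl groups at C2 and C5. It is reached by double acylation of a 2,5-dilithioimidazole, fluoride-to-amine exchange and N-formylation. SEM removal ends the synthesis.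

Key step: step 6

Assumption: the N–H tautomers of the free imidazole equilibrate rapidly, so the 2,5-disubstituted ring becomes identical with the 2,4-disubstituted ring of the target once N1 is unprotected; the target has no stereocentre.

**Step 1**
Reactants: 1 imidazole; 2 2-(trimethylsilyl)ethoxymethyl chloride (SEMCl)
Product: 4 1-{[2-(trimethylsilyl)ethoxy]methyl}-1H-imidazole (1-SEM-imidazole), via sodium imidazolide 3 (not isolated)
Conditions: NaH, THF, 0 °C; then 2, 0 °C → rt
Reagents that add atoms: none
Why: SN2 N-alkylation of the symmetric imidazolide anion by a highly reactive chloromethyl ether is the standard SEM protection, and only one product can form because both nitrogens of the anion are equivalent.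

**Step 2**
Reactants: 5 4-bromo-2-fluorobenzoic acid
Product: 7 4-bromo-2-fluoro-N-methoxy-N-methylbenzamide, via acyl imidazolide 6 (not isolated)
Conditions: CDI, CH2Cl2, rt; then MeNHOMe·HCl, rt
Reagents that add atoms: N,O-dimethylhydroxylamine hydrochloride, CNOC.Cl
Why: Weinreb amide formation by acyl transfer from the imidazolide is a mild amide coupling that needs no added base and leaves the C–F and C–Br bonds alone.

**Step 3**
Reactants: 4 1-SEM-imidazole; 7 4-bromo-2-fluoro-N-methoxy-N-methylbenzamide (2.3 equiv)
Product: 10 1-SEM-2,5-bis(4-bromo-2-fluorobenzoyl)imidazole, via 2,5-dilithioimidazole 8 (not isolated), via bis-hemiaminal dilithium salt 9 (not isolated)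
Conditions: n-BuLi (2.1 equiv), TMEDA (2.1 equiv), THF, −78 → −10 °C, 1 h; recool to −78 °C, cannulate into 7 in THF, −78 → 0 °C; sat. aq NH4Cl
Reagents that add atoms: none
Why: Directed 2,5-dilithiation of an N-alkoxymethylimidazole (C2–H is the most acidic site and the SEM oxygen guides the second base to C5–H) followed by Weinreb ketone synthesis makes both C–Li bonds before any bromoarene or ketone is in the flask, so no alkyllithium can attack a C–Br bond, the acidic C–H between F and Br or a carbonyl group, and the chelated adduct 9 releases the two ketones only on quenching, which rules out over-addition.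

**Step 4**
Reactants: 10 1-SEM-2,5-bis(4-bromo-2-fluorobenzoyl)imidazole
Product: 11 1-SEM-2,5-bis(2-amino-4-bromobenzoyl)imidazole
Conditions: 28% aq NH3, DMSO, 100 °C, sealed vessel
Reagents that add atoms: ammonia, N
Why: In this nucleophilic aromatic substitution by addition–elimination each fluoride sits ortho to a strongly withdrawing hetaryl ketone and leaves far more readily than the para bromide, and the hydrogen-bonded aminoketone ring formed first is too electron-rich for a further substitution, while SEM is inert to base.

**Step 5**
Reactants: 11 1-SEM-2,5-bis(2-amino-4-bromobenzoyl)imidazole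
Product: 12 1-SEM-2,5-bis[4-bromo-2-(formylamino)benzoyl]imidazole
Conditions: HCO2H/Ac2O (premixed, 55 °C, 2 h), THF, 0 °C → rt
Reagents that add atoms: acetic formic anhydride (from formic acid and acetic anhydride), CC(=O)OC=O
Why: N-Formylation with the mixed anhydride, which transfers only its more electrophilic formyl group, is strong enough for these weakly nucleophilic ortho-acylanilines, spares SEM at or below room temperature, and any transient acylation of imidazole N3 is undone on aqueous work-up.

**Step 6**
Reactants: 12 1-SEM-2,5-bis[4-bromo-2-(formylamino)benzoyl]imidazole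
Product: 13 1-SEM-2,5-bis(6-bromo-1H-indol-3-yl)imidazole
Conditions: TiCl3 (10 equiv), Zn dust (20 equiv), THF, reflux, 2 h; then 12 in THF by syringe pump (final ca. 0.01 M), reflux, 1–2 h; aq K2CO3, Celite
Reagents that add atoms: none
Why: Fürstner indole synthesis, the intramolecular oxo-amide version of the McMurry coupling: low-valent titanium passes electrons to each diaryl ketone, the most easily reduced group present because it is conjugated with a bromoarene and an electron-poor imidazole, and the titanium-bound ketyl (or dianion) carbon then adds to the neighbouring formamide C=O, which coordinates to the same oxophilic metal. Each pyrrole ring closes in a 5-exo-trig mode (future C3 attacks the formyl carbon, whose oxygen stays outside the new ring), and titanium then removes both oxygens of the vicinal diolate, a deoxygenation driven by the strength of Ti–O bonds and the gain of indole aromaticity. The closest known cases are ortho-aroyl and ortho-(azol-2-ylcarbonyl)formanilides, which give 2-unsubstituted 3-(het)arylindoles; here the same event takes place at two independent sites, and the two ketone carbons cannot couple with each other because that bond would have to bridge imidazole C2 and C5. No stereocentre is created. The step needs ring closure to outrun intermolecular pinacol coupling, which the ortho arrangement and slow addition into a large excess of pre-reduced reagent secure, and it needs both C–Br bonds to survive, which is credible because bromobenzophenones are routinely carried through McMurry olefinations with the same reagents and the contact time is kept short. The position of bromine is not at stake, since the ring carbon para to the ketone necessarily becomes C6, and SEM is a spectator whose accidental loss would only anticipate step 7.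

**Step 7**
Reactants: 13 1-SEM-2,5-bis(6-bromo-1H-indol-3-yl)imidazole
Product: 15 nortopsentin A [2,4-bis(6-bromo-1H-indol-3-yl)-1H-imidazole], via nortopsentin A hydrochloride 14 (not isolated)
Conditions: 6 M aq HCl, EtOH, 80 °C; then aq NaHCO3
Reagents that add atoms: none
Why: Acid hydrolysis of the N,O-acetal is the standard SEM cleavage on imidazoles, and it should be clean here because the protonated imidazole is a good leaving group and, as a cationic substituent on both indole C3 atoms, deactivates the indoles toward the liberated formaldehyde.

**Compound list**
1 | imidazole | c1c[nH]cn1 | starting material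
2 | 2-(trimethylsilyl)ethoxymethyl chloride | C[Si](C)(C)CCOCCl | starting material
3 | sodium imidazolide | [Na+].c1c[n-]cn1 | intermediate
4 | 1-SEM-imidazole | C[Si](C)(C)CCOCn1ccnc1 | intermediate
5 | 4-bromo-2-fluorobenzoic acid | OC(=O)c1ccc(Br)cc1F | starting material
6 | 1-(4-bromo-2-fluorobenzoyl)imidazole | O=C(c1ccc(Br)cc1F)n1ccnc1 | intermediate
7 | 4-bromo-2-fluoro-N-methoxy-N-methylbenzamide | CON(C)C(=O)c1ccc(Br)cc1F | intermediate
8 | 2,5-dilithio-1-SEM-imidazole | C[Si](C)(C)CCOCn1c([Li])cnc1[Li] | intermediate
9 | dilithium salt of the twofold tetrahedral adduct of 8 with 7 (mixture of diastereomers) | C[Si](C)(C)CCOCn1c(C([O-])(N(C)OC)c2ccc(Br)cc2F)cnc1C([O-])(N(C)OC)c1ccc(Br)cc1F.[Li+].[Li+] | intermediate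
10 | 1-SEM-2,5-bis(4-bromo-2-fluorobenzoyl)imidazole | C[Si](C)(C)CCOCn1c(C(=O)c2ccc(Br)cc2F)cnc1C(=O)c1ccc(Br)cc1F | intermediate
11 | 1-SEM-2,5-bis(2-amino-4-bromobenzoyl)imidazole | C[Si](C)(C)CCOCn1c(C(=O)c2ccc(Br)cc2N)cnc1C(=O)c1ccc(Br)cc1N | intermediate
12 | 1-SEM-2,5-bis[4-bromo-2-(formylamino)benzoyl]imidazole | O=CNc1cc(Br)ccc1C(=O)c1cnc(C(=O)c2ccc(Br)cc2NC=O)n1COCC[Si](C)(C)C | intermediate
13 | 1-SEM-2,5-bis(6-bromo-1H-indol-3-yl)imidazole | C[Si](C)(C)CCOCn1c(-c2c[nH]c3cc(Br)ccc23)cnc1-c1c[nH]c2cc(Br)ccc12 | intermediate
14 | nortopsentin A hydrochloride | Brc1ccc2c(-c3c[nH]c(-c4c[nH]c5cc(Br)ccc45)n3)c[nH]c2c1.Cl | intermediate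
15 | nortopsentin A | Brc1ccc2c(-c3c[nH]c(-c4c[nH]c5cc(Br)ccc45)n3)c[nH]c2c1 | target

**Totals**
- Total step count: 7.
- Longest linear sequence: 6 (steps 1, 3, 4, 5, 6, 7).

**Steps most likely to fail**

Risk 1, step 6. Several things could go wrong:
- reductive loss of bromine;
- intermolecular ketone–ketone coupling;
- plain reduction of a ketone without C–C bond formation;
- stalling after only one ring closure because the basic imidazole ties up titanium.

The fallback replaces reductive coupling by a redox-neutral polar one-carbon annulation, so no reducing metal meets the C–Br bonds. It sets out from diamine 11 and skips step 5.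
- Corey–Chaykovsky methylenation with trimethylsulfonium iodide and NaH in DMSO–THF would convert both ketones into 1-SEM-2,5-bis[2-(2-amino-4-bromophenyl)oxiran-2-yl]imidazole F1.
- On warming, each ortho-amino group opens its epoxide at the CH2 terminus to give 1-SEM-2,5-bis(6-bromo-3-hydroxyindolin-3-yl)imidazole F2.
- Catalytic TsOH then removes two molecules of water, and the route is rejoined at 13.
- Conversion of ortho-aminoaryl ketones into 3-substituted indoles with sulfur methylides is known chemistry.

Risk 2, step 3. The second metalation may be incomplete. Bromine–lithium or proton transfer between the hetaryllithium centres and the bromofluoroarene may also occur before carbonyl addition is over. Both would erode the double acylation. The fallback exchanges the roles of nucleophile and electrophile and sets out from 4.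
- The dianion 8 is quenched with DMF, an electrophile without sensitive sites, to give 1-SEM-imidazole-2,5-dicarbaldehyde F3, which is easily separated from any monoaldehyde.
- Commercial 4-bromo-2-fluoro-1-iodobenzene (Fc1cc(Br)ccc1I) undergoes selective iodine–magnesium exchange with i-PrMgCl·LiCl in THF at −40 °C to give (4-bromo-2-fluorophenyl)magnesium chloride F4.
- F4 adds to both formyl groups to give 1-SEM-2,5-bis[(4-bromo-2-fluorophenyl)(hydroxy)methyl]imidazole F5.
- MnO2 in CH2Cl2 oxidises both carbinols, and the route is rejoined at 10.

Risk 3, step 4. The second substitution may be sluggish. At the temperature that ammonia needs, attack at the bromine-bearing carbon or cleavage of the acyl–imidazole bond could compete. The fallback uses a stronger, non-volatile nitrogen nucleophile with a removable benzyl group and sets out from 10.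
- 2,4-Dimethoxybenzylamine with K2CO3 in DMSO at 60–70 °C would give 1-SEM-2,5-bis{4-bromo-2-[(2,4-dimethoxybenzyl)amino]benzoyl}imidazole F6 without a pressure vessel.
- Brief treatment with TFA in CH2Cl2 at room temperature cleaves both electron-rich benzyl groups while N-SEM on imidazole persists, and the route is rejoined at 11.

**Further compounds**
F1 | step 6 | 1-SEM-2,5-bis[2-(2-amino-4-bromophenyl)oxiran-2-yl]imidazole (mixture of diastereomers) | C[Si](C)(C)CCOCn1c(C2(CO2)c2ccc(Br)cc2N)cnc1C1(CO1)c1ccc(Br)cc1N
F2 | step 6 | 1-SEM-2,5-bis(6-bromo-3-hydroxyindolin-3-yl)imidazole (mixture of diastereomers) | C[Si](C)(C)CCOCn1c(C2(O)CNc3cc(Br)ccc23)cnc1C1(O)CNc2cc(Br)ccc12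
F3 | step 3 | 1-SEM-imidazole-2,5-dicarbaldehyde | C[Si](C)(C)CCOCn1c(C=O)cnc1C=O
F4 | step 3 | (4-bromo-2-fluorophenyl)magnesium chloride | Fc1cc(Br)ccc1[Mg]Cl
F5 | step 3 | 1-SEM-2,5-bis[(4-bromo-2-fluorophenyl)(hydroxy)methyl]imidazole (mixture of diastereomers) | C[Si](C)(C)CCOCn1c(C(O)c2ccc(Br)cc2F)cnc1C(O)c1ccc(Br)cc1F
F6 | step 4 | 1-SEM-2,5-bis{4-bromo-2-[(2,4-dimethoxybenzyl)amino]benzoyl}imidazole | C[Si](C)(C)CCOCn1c(C(=O)c2ccc(Br)cc2NCc2ccc(OC)cc2OC)cnc1C(=O)c1ccc(Br)cc1NCc1ccc(OC)cc1OC
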